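Everything rests on building ring A of the isoquinoline (C4a, C5, C6, C7, C8, C8a) onto a finished naphthalene, so that the crowded C5–C1′ biaryl bond never has to be made by coupling. The feature used is the meta pair of oxygens at C6 and C8 around the bare C7, flanked by aryl-bearing C5 and alkyl-bearing C4a, which is the signature of a vinylketene–ynol ether benzannulation. In one operation, Wolff rearrangement, [2+2] addition, ring opening and 6π closure deliver the C6 phenol. The precursor is an (E)-α′-diazo enone with the naphthyl group on its β-carbon and an (S)-2-[N(Boc)2]propyl arm on its α-carbon; its partner is methoxyacetylene.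

Key step: step 12

Assumption: the SMILES fixes C1 and C3 (both S, methyl groups trans) and leaves the C5–C1′ axis open. That axis is configurationally stable and is not expected to be controlled by the benzannulation. All compounds from the benzannulation product onward are therefore carried as pairs of atropo-diastereomers, both of which fit the given structure and which can be separated by chromatography at the final amine.

Step 1
Reactants: 1 N,N-diethyl-2-methoxybenzamide; 2 3-bromo-2-methylprop-1-ene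
Product: 5 N,N-diethyl-2-methoxy-6-(2-methylprop-2-en-1-yl)benzamide, via ortho-lithiated benzamide 3 (not isolated), via arylmagnesium bromide 4 (not isolated)
Conditions: s-BuLi, TMEDA, THF, −78 °C; MgBr2·OEt2, −78 to 0 °C; 2, 0 °C to rt
Reagents that add atoms: none
Why: Directed ortho-metalation: the tertiary amide outranks the methoxy group as director, so lithiation occurs at C6, and exchange of lithium for magnesium gives a less basic aryl nucleophile that is allylated cleanly by 2.

Step 2
Reactants: 5 N,N-diethyl-2-methoxy-6-(2-methylprop-2-en-1-yl)benzamide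
Product: 6 8-methoxy-3-methylnaphthalen-1-ol
Conditions: MeLi (2.2 equiv), THF, −78 °C to rt; 1 M aq HCl
Reagents that add atoms: none
Why: Anionic annulation of an ortho-allylbenzamide: MeLi removes a benzylic–allylic proton, the terminal allyl carbon acylates on the neighbouring hindered amide in a six-membered closure, and loss of diethylamide with tautomerization gives the 1-naphthol with its methyl group at C3.

Step 3
Reactants: 6 8-methoxy-3-methylnaphthalen-1-ol
Product: 7 1,8-dimethoxy-3-methylnaphthalene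
Conditions: NaH, MeI, DMF, 0 °C to rt
Reagents that add atoms: iodomethane, CI
Why: Williamson ether synthesis, in which full deprotonation with NaH breaks the peri hydrogen bond to the C8 methoxy group that would otherwise slow the methylation.

Step 4
Reactants: 7 1,8-dimethoxy-3-methylnaphthalene
Product: 8 1-bromo-4,5-dimethoxy-2-methylnaphthalene
Conditions: NBS (1.0 equiv), MeCN, 0 °C, dark
Reagents that add atoms: N-bromosuccinimide, O=C1CCC(=O)N1Br
Why: Electrophilic aromatic bromination should go to the α-position para to a methoxy group in the ring that the methyl group makes the more electron-rich, while polar solvent, low temperature and darkness suppress radical attack on the benzylic methyl group.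

Step 5
Reactants: 8 1-bromo-4,5-dimethoxy-2-methylnaphthalene
Product: 10 4,5-dimethoxy-2-methylnaphthalene-1-carbaldehyde, via naphthyllithium 9 (not isolated)
Conditions: n-BuLi, THF, −78 °C; DMF, −78 °C to rt; 1 M aq HCl
Reagents that add atoms: N,N-dimethylformamide, CN(C)C=O
Why: Bromine–lithium exchange followed by formylation with DMF (Bouveault aldehyde synthesis) places the formyl group exactly where the bromine stood, so the regiochemistry is settled in step 4.

Step 6
Reactants: 11 prop-2-enyl 2-(diethoxyphosphoryl)acetate; 12 tert-butyl (4S)-4-methyl-1,2,3-oxathiazolidine-3-carboxylate 2,2-dioxide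
Product: 14 prop-2-enyl (4S)-4-[(tert-butoxycarbonyl)amino]-2-(diethoxyphosphoryl)pentanoate (both C2 epimers), via sodium N-sulfamate 13 (not isolated)
Conditions: NaH, DMF, 0 °C to rt; then 1 M aq HCl–Et2O, rt
Reagents that add atoms: none
Why: SN2 opening of the cyclic sulfamidate at its primary C–O carbon by the soft phosphonoacetate anion leaves the stereocentre untouched (S retained), the anionic N-sulfamate cannot lactamize, mild acid then cleaves only the N–S bond, and the epimeric C2 centre disappears in step 7.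

Step 7
Reactants: 14 prop-2-enyl (4S)-4-[(tert-butoxycarbonyl)amino]-2-(diethoxyphosphoryl)pentanoate; 10 4,5-dimethoxy-2-methylnaphthalene-1-carbaldehyde
Product: 15 prop-2-enyl (2E,4S)-4-[(tert-butoxycarbonyl)amino]-2-[(4,5-dimethoxy-2-methylnaphthalen-1-yl)methylidene]pentanoate
Conditions: NaH (1.05 equiv), THF, 0 to 50 °C
Reagents that add atoms: none
Why: Horner–Wadsworth–Emmons olefination: the phosphonoacetate C–H is far more acidic than the carbamate N–H, so one equivalent of base suffices, and reversible addition with elimination through the less crowded arrangement should place the bulky naphthyl group trans to the ester (E).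

Step 8
Reactants: 15 prop-2-enyl (2E,4S)-4-[(tert-butoxycarbonyl)amino]-2-[(4,5-dimethoxy-2-methylnaphthalen-1-yl)methylidene]pentanoate
Product: 16 prop-2-enyl (2E,4S)-4-[bis(tert-butoxycarbonyl)amino]-2-[(4,5-dimethoxy-2-methylnaphthalen-1-yl)methylidene]pentanoate
Conditions: Boc2O, DMAP, MeCN, rt
Reagents that add atoms: di-tert-butyl dicarbonate, CC(C)(C)OC(=O)OC(=O)OC(C)(C)C
Why: DMAP-catalysed tert-butoxycarbonylation of the carbamate N–H, placed after the olefination so that no acidic phosphonoacetate C–H can be acylated and no carbanion can attack a Boc group.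

Step 9
Reactants: 16 prop-2-enyl (2E,4S)-4-[bis(tert-butoxycarbonyl)amino]-2-[(4,5-dimethoxy-2-methylnaphthalen-1-yl)methylidene]pentanoate
Product: 17 (2E,4S)-4-[bis(tert-butoxycarbonyl)amino]-2-[(4,5-dimethoxy-2-methylnaphthalen-1-yl)methylidene]pentanoic acid
Conditions: Pd(PPh3)4 (5 mol %), morpholine, THF, rt; aq citric acid
Reagents that add atoms: none
Why: Tsuji–Trost deallylation: zerovalent palladium transfers the allyl group to morpholine under neutral conditions, which spares the imidodicarbonate that saponification of a hindered conjugated ester could erode.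

Step 10
Reactants: 17 (2E,4S)-4-[bis(tert-butoxycarbonyl)amino]-2-[(4,5-dimethoxy-2-methylnaphthalen-1-yl)methylidene]pentanoic acid
Product: 20 di-tert-butyl N-[(2S,4E)-4-(diazoacetyl)-5-(4,5-dimethoxy-2-methylnaphthalen-1-yl)pent-4-en-2-yl]imidodicarbonate, via acid chloride 18 (not isolated), via C-silyl diazo ketone 19 (not isolated)
Conditions: 1-chloro-N,N,2-trimethylprop-1-en-1-amine, CH2Cl2, 0 °C to rt; TMSCHN2 (2.5 equiv), THF–MeCN, 0 °C; aq NaHCO3, SiO2
Reagents that add atoms: (trimethylsilyl)diazomethane, C[Si](C)(C)C=[N+]=[N-]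
Why: Arndt–Eistert-type acylation of a diazoalkane: the α-chloroenamine makes the acid chloride without free HCl so both Boc groups survive, the bulky silyl diazoalkane attacks the acyl carbon but should be too hindered for dipolar cycloaddition to the trisubstituted, aryl-shielded alkene, and the C-silyl group falls off on work-up.

Step 11
Reactants: 21 2-chloro-1,1-dimethoxyethane
Product: 23 methoxyacetylene, via sodium methoxyacetylide 22 (not isolated)
Conditions: NaNH2 (3.1 equiv), liquid NH3, −33 °C; evaporate NH3; cold saturated aq NaCl, −20 °C; distil (bp 23 °C) into toluene at −78 °C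
Reagents that add atoms: none
Why: Double β-elimination (loss of methanol and of HCl) with excess sodium amide, the alkynyl ether being held as its acetylide until the cold aqueous quench, after which its low boiling point allows direct distillation into the solvent of step 12.

Step 12
Reactants: 20 di-tert-butyl N-[(2S,4E)-4-(diazoacetyl)-5-(4,5-dimethoxy-2-methylnaphthalen-1-yl)pent-4-en-2-yl]imidodicarbonate; 23 methoxyacetylene
Product: 28 di-tert-butyl N-[(2S)-1-[3-hydroxy-5-methoxy-2-(4,5-dimethoxy-2-methylnaphthalen-1-yl)phenyl]propan-2-yl]imidodicarbonate, via vinylketene 24 (not isolated), via 4-alkenylcyclobutenone 25 (not isolated), via dienylketene 26 (not isolated), via cyclohexadienone 27 (not isolated)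
Conditions: 23 (5 equiv), toluene, hν (medium-pressure Hg lamp, Pyrex filter), 0 °C; Ar purge; then 90 °C
Reagents that add atoms: none
Why: Light expels N2 from 20 and the alkenyl group shifts from the carbonyl carbon to the diazo carbon (Wolff rearrangement, making C4a–C8a) to give 24, whose carbonyl carbon (future C6) bonds to the nucleophilic unsubstituted alkyne carbon (C7) and whose α-carbon (C8a) bonds to the methoxy-bearing carbon (C8) in a [2+2] cycloaddition. Cyclobutenone 25 opens by reversible four-electron electrocyclic cleavage of its C6–C8a bond to 26, ring A then closes by disrotatory six-electron electrocyclization forming C5–C6, and 27 tautomerizes irreversibly to the phenol. The closest known reaction type is the Danheiser benzannulation in its diazo ketone version with alkynyl ethers. No lasting stereocentre is created, since the sp3 centres of 25 and 27 are transient, the (S) centre of the side chain is a spectator, and the new C5–C1′ axis should form without useful control. The regiochemistry needed (methoxy group meta to the hydroxyl with C7–H between them) follows from the matched polarity of ketene and ynol ether. The E alkene holds the naphthyl group on the outside of the closing triene, photochemical E/Z scrambling still converges on 28 because that carbon becomes aromatic, closure of the ketene onto the naphthalene is a dead end because C2′ and C8a′ are fully substituted, the N(Boc)2 group offers no N–H to the ketenes, and purging the volatile alkyne before heating keeps it from adding to the phenol.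

Step 13
Reactants: 28 di-tert-butyl N-[(2S)-1-[3-hydroxy-5-methoxy-2-(4,5-dimethoxy-2-methylnaphthalen-1-yl)phenyl]propan-2-yl]imidodicarbonate
Product: 29 di-tert-butyl N-[(2S)-1-[3,5-dimethoxy-2-(4,5-dimethoxy-2-methylnaphthalen-1-yl)phenyl]propan-2-yl]imidodicarbonate
Conditions: MeI, K2CO3, DMF, rt
Reagents that add atoms: iodomethane, CI
Why: Williamson ether synthesis at the only acidic site, under carbonate conditions at room temperature that do not touch the imidodicarbonate.

Step 14
Reactants: 29 di-tert-butyl N-[(2S)-1-[3,5-dimethoxy-2-(4,5-dimethoxy-2-methylnaphthalen-1-yl)phenyl]propan-2-yl]imidodicarbonate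
Product: 31 N-[(2S)-1-[3,5-dimethoxy-2-(4,5-dimethoxy-2-methylnaphthalen-1-yl)phenyl]propan-2-yl]acetamide, via primary ammonium trifluoroacetate 30 (not isolated)
Conditions: TFA, CH2Cl2, 0 °C to rt; concentrate; Ac2O, Et3N, CH2Cl2, 0 °C to rt
Reagents that add atoms: acetic anhydride, CC(=O)OC(C)=O
Why: Acidolysis of both tert-butyl carbamates followed by N-acetylation of the liberated primary amine in the same flask, neither operation touching the C–N stereocentre.

Step 15
Reactants: 31 N-[(2S)-1-[3,5-dimethoxy-2-(4,5-dimethoxy-2-methylnaphthalen-1-yl)phenyl]propan-2-yl]acetamide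
Product: 32 (3S)-5-(4,5-dimethoxy-2-methylnaphthalen-1-yl)-6,8-dimethoxy-1,3-dimethyl-3,4-dihydroisoquinoline
Conditions: POCl3, 2,4,6-collidine, MeCN, reflux; aq NaHCO3
Reagents that add atoms: none
Why: Bischler–Napieralski cyclodehydration: the activated acetamide can reach only C8a because C5 is blocked by the naphthyl group, and C8a lies ortho to the C8 and para to the C6 methoxy group, so the six-membered closure is favoured and C3 is not affected.

Step 16
Reactants: 32 (3S)-5-(4,5-dimethoxy-2-methylnaphthalen-1-yl)-6,8-dimethoxy-1,3-dimethyl-3,4-dihydroisoquinoline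
Product: 33 (1S,3S)-5-(4,5-dimethoxy-2-methylnaphthalen-1-yl)-6,8-dimethoxy-1,3-dimethyl-1,2,3,4-tetrahydroisoquinoline
Conditions: AlMe3, LiAlH4, THF, −78 to 0 °C; H2O
Reagents that add atoms: none
Why: Lewis acid-directed imine reduction: AlMe3 binds the nitrogen and the resulting strain drives the C3 methyl group pseudoaxial, so that stereoelectronically preferred axial hydride delivery to C1 through a chair-like transition state should place the C1 methyl group trans to it and set C1 as S under control of C3.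

Compound list
1 | N,N-diethyl-2-methoxybenzamide | CCN(CC)C(=O)c1ccccc1OC | starting material
2 | 3-bromo-2-methylprop-1-ene | C=C(C)CBr | starting material
3 | [2-(diethylcarbamoyl)-3-methoxyphenyl]lithium | CCN(CC)C(=O)c1c([Li])cccc1OC | intermediate
4 | [2-(diethylcarbamoyl)-3-methoxyphenyl]magnesium bromide | CCN(CC)C(=O)c1c([Mg]Br)cccc1OC | intermediate
5 | N,N-diethyl-2-methoxy-6-(2-methylprop-2-en-1-yl)benzamide | CCN(CC)C(=O)c1c(CC(C)=C)cccc1OC | intermediate
6 | 8-methoxy-3-methylnaphthalen-1-ol | COc1cccc2cc(C)cc(O)c12 | intermediate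
7 | 1,8-dimethoxy-3-methylnaphthalene | COc1cccc2cc(C)cc(OC)c12 | intermediate
8 | 1-bromo-4,5-dimethoxy-2-methylnaphthalene | Brc1c(C)cc(OC)c2c(OC)cccc12 | intermediate
9 | (4,5-dimethoxy-2-methylnaphthalen-1-yl)lithium | [Li]c1c(C)cc(OC)c2c(OC)cccc12 | intermediate
10 | 4,5-dimethoxy-2-methylnaphthalene-1-carbaldehyde | O=Cc1c(C)cc(OC)c2c(OC)cccc12 | intermediate
11 | prop-2-enyl 2-(diethoxyphosphoryl)acetate (allyl diethylphosphonoacetate) | C=CCOC(=O)CP(=O)(OCC)OCC | starting material
12 | tert-butyl (4S)-4-methyl-1,2,3-oxathiazolidine-3-carboxylate 2,2-dioxide | C[C@H]1COS(=O)(=O)N1C(=O)OC(C)(C)C | starting material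
13 | sodium N-(tert-butoxycarbonyl)-N-[(2S)-4-(diethoxyphosphoryl)-5-oxo-5-(prop-2-enyloxy)pentan-2-yl]sulfamate | C=CCOC(=O)C(C[C@H](C)N(C(=O)OC(C)(C)C)S(=O)(=O)[O-])P(=O)(OCC)OCC.[Na+] | intermediate
14 | prop-2-enyl (4S)-4-[(tert-butoxycarbonyl)amino]-2-(diethoxyphosphoryl)pentanoate, both C2 epimers | C=CCOC(=O)C(C[C@H](C)NC(=O)OC(C)(C)C)P(=O)(OCC)OCC | intermediate
15 | prop-2-enyl (2E,4S)-4-[(tert-butoxycarbonyl)amino]-2-[(4,5-dimethoxy-2-methylnaphthalen-1-yl)methylidene]pentanoate | C=CCOC(=O)/C(C[C@H](C)NC(=O)OC(C)(C)C)=C/c1c(C)cc(OC)c2c(OC)cccc12 | intermediate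
16 | prop-2-enyl (2E,4S)-4-[bis(tert-butoxycarbonyl)amino]-2-[(4,5-dimethoxy-2-methylnaphthalen-1-yl)methylidene]pentanoate | C=CCOC(=O)/C(C[C@H](C)N(C(=O)OC(C)(C)C)C(=O)OC(C)(C)C)=C/c1c(C)cc(OC)c2c(OC)cccc12 | intermediate
17 | (2E,4S)-4-[bis(tert-butoxycarbonyl)amino]-2-[(4,5-dimethoxy-2-methylnaphthalen-1-yl)methylidene]pentanoic acid | OC(=O)/C(C[C@H](C)N(C(=O)OC(C)(C)C)C(=O)OC(C)(C)C)=C/c1c(C)cc(OC)c2c(OC)cccc12 | intermediate
18 | (2E,4S)-4-[bis(tert-butoxycarbonyl)amino]-2-[(4,5-dimethoxy-2-methylnaphthalen-1-yl)methylidene]pentanoyl chloride | ClC(=O)/C(C[C@H](C)N(C(=O)OC(C)(C)C)C(=O)OC(C)(C)C)=C/c1c(C)cc(OC)c2c(OC)cccc12 | intermediate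
19 | di-tert-butyl N-[(2S,4E)-4-[diazo(trimethylsilyl)acetyl]-5-(4,5-dimethoxy-2-methylnaphthalen-1-yl)pent-4-en-2-yl]imidodicarbonate | C[Si](C)(C)C(=[N+]=[N-])C(=O)/C(C[C@H](C)N(C(=O)OC(C)(C)C)C(=O)OC(C)(C)C)=C/c1c(C)cc(OC)c2c(OC)cccc12 | intermediate
20 | di-tert-butyl N-[(2S,4E)-4-(diazoacetyl)-5-(4,5-dimethoxy-2-methylnaphthalen-1-yl)pent-4-en-2-yl]imidodicarbonate | [N-]=[N+]=CC(=O)/C(C[C@H](C)N(C(=O)OC(C)(C)C)C(=O)OC(C)(C)C)=C/c1c(C)cc(OC)c2c(OC)cccc12 | intermediate
21 | 2-chloro-1,1-dimethoxyethane (chloroacetaldehyde dimethyl acetal) | COC(CCl)OC | starting material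
22 | sodium methoxyacetylide | [Na+].[C-]#COC | intermediate
23 | methoxyacetylene | COC#C | intermediate
24 | di-tert-butyl N-[(2S,4E)-5-(4,5-dimethoxy-2-methylnaphthalen-1-yl)-4-(2-oxoethenyl)pent-4-en-2-yl]imidodicarbonate (vinylketene) | O=C=C/C(C[C@H](C)N(C(=O)OC(C)(C)C)C(=O)OC(C)(C)C)=C/c1c(C)cc(OC)c2c(OC)cccc12 | intermediate
25 | di-tert-butyl N-[(2S,4E)-5-(4,5-dimethoxy-2-methylnaphthalen-1-yl)-4-(2-methoxy-4-oxocyclobut-2-en-1-yl)pent-4-en-2-yl]imidodicarbonate, both ring epimers | O=C1C=C(OC)C1/C(C[C@H](C)N(C(=O)OC(C)(C)C)C(=O)OC(C)(C)C)=C/c1c(C)cc(OC)c2c(OC)cccc12 | intermediate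
26 | dienylketene O=C=CH–C(OMe)=CH–C(CH2R)=CH–naphthyl, ketenyl and alkenyl groups cis on the central double bond, R = (S)-CH(CH3)N(Boc)2 | O=C=C/C(OC)=C\C(C[C@H](C)N(C(=O)OC(C)(C)C)C(=O)OC(C)(C)C)=C\c1c(C)cc(OC)c2c(OC)cccc12 | intermediate
27 | di-tert-butyl N-[(2S)-1-[6-(4,5-dimethoxy-2-methylnaphthalen-1-yl)-3-methoxy-5-oxocyclohexa-1,3-dien-1-yl]propan-2-yl]imidodicarbonate, both ring epimers | O=C1C=C(OC)C=C(C[C@H](C)N(C(=O)OC(C)(C)C)C(=O)OC(C)(C)C)C1c1c(C)cc(OC)c2c(OC)cccc12 | intermediate
28 | di-tert-butyl N-[(2S)-1-[3-hydroxy-5-methoxy-2-(4,5-dimethoxy-2-methylnaphthalen-1-yl)phenyl]propan-2-yl]imidodicarbonate | Oc1cc(OC)cc(C[C@H](C)N(C(=O)OC(C)(C)C)C(=O)OC(C)(C)C)c1-c1c(C)cc(OC)c2c(OC)cccc12 | intermediate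
29 | di-tert-butyl N-[(2S)-1-[3,5-dimethoxy-2-(4,5-dimethoxy-2-methylnaphthalen-1-yl)phenyl]propan-2-yl]imidodicarbonate | COc1cc(OC)cc(C[C@H](C)N(C(=O)OC(C)(C)C)C(=O)OC(C)(C)C)c1-c1c(C)cc(OC)c2c(OC)cccc12 | intermediate
30 | (2S)-1-[3,5-dimethoxy-2-(4,5-dimethoxy-2-methylnaphthalen-1-yl)phenyl]propan-2-amine trifluoroacetate | COc1cc(OC)cc(C[C@H](C)N)c1-c1c(C)cc(OC)c2c(OC)cccc12.OC(=O)C(F)(F)F | intermediate
31 | N-[(2S)-1-[3,5-dimethoxy-2-(4,5-dimethoxy-2-methylnaphthalen-1-yl)phenyl]propan-2-yl]acetamide | COc1cc(OC)cc(C[C@H](C)NC(C)=O)c1-c1c(C)cc(OC)c2c(OC)cccc12 | intermediate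
32 | (3S)-5-(4,5-dimethoxy-2-methylnaphthalen-1-yl)-6,8-dimethoxy-1,3-dimethyl-3,4-dihydroisoquinoline | COc1cc(OC)c2c(c1-c1c(C)cc(OC)c3c(OC)cccc13)C[C@H](C)N=C2C | intermediate
33 | (1S,3S)-5-(4,5-dimethoxy-2-methylnaphthalen-1-yl)-6,8-dimethoxy-1,3-dimethyl-1,2,3,4-tetrahydroisoquinoline | COc1cc(OC)c2c(c1-c1c(C)cc(OC)c3c(OC)cccc13)C[C@H](C)N[C@H]2C | target

Total step count: 16. Longest linear sequence: 14 (steps 1–5, 7–10, 12–16).

Steps most likely to fail

Step 12.
- What may go wrong: The naphthyl chromophore may take most of the light or pass triplet energy to the diazo ketone, so that nitrogen is lost without the Wolff shift. The ketenes may oligomerize. The sequence may also stall before the six-electron closure next to the very bulky aryl group.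
- Fallback: It gives up ring construction in favour of a biaryl coupling, sets out from 8 and rejoins the route at 31.
- Bromide 8 is lithiated to 9 (n-BuLi, THF, −78 °C) and treated with B(OMe)3 and then dilute acid to give (4,5-dimethoxy-2-methylnaphthalen-1-yl)boronic acid F1.
- In parallel, commercial 3,5-dimethoxyphenylmagnesium bromide opens commercial tert-butyl (S)-2-methylaziridine-1-carboxylate at its CH2 carbon under CuBr·SMe2 catalysis. This gives tert-butyl N-[(2S)-1-(3,5-dimethoxyphenyl)propan-2-yl]carbamate F2.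
- N-Iodosuccinimide in MeCN iodinates F2 ortho to the side chain and para to a methoxy group, giving tert-butyl N-[(2S)-1-(2-iodo-3,5-dimethoxyphenyl)propan-2-yl]carbamate F3.
- Suzuki–Miyaura coupling of F1 with F3 (Pd(OAc)2, SPhos, K3PO4, toluene–water, 100 °C) gives tert-butyl N-[(2S)-1-[3,5-dimethoxy-2-(4,5-dimethoxy-2-methylnaphthalen-1-yl)phenyl]propan-2-yl]carbamate F4.
- The conditions of step 14 take F4 through 30 to 31.

Step 7.
- What may go wrong: Addition of the α-branched phosphonate anion to a hindered, electron-rich aldehyde may be slow, and the E selectivity may erode on heating.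
- Fallback: It replaces olefination by aldol addition and elimination on a lactam, sets out from 10 and rejoins at 15.
- The lithium enolate (LiHMDS, THF, −78 °C) of commercial tert-butyl (2S)-2-methyl-5-oxopyrrolidine-1-carboxylate adds to 10. This gives tert-butyl (2S)-4-[(4,5-dimethoxy-2-methylnaphthalen-1-yl)(hydroxy)methyl]-2-methyl-5-oxopyrrolidine-1-carboxylate F5.
- MsCl and Et3N convert F5 into tert-butyl (2S)-4-[(4,5-dimethoxy-2-methylnaphthalen-1-yl)(methylsulfonyloxy)methyl]-2-methyl-5-oxopyrrolidine-1-carboxylate F6.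
- DBU-induced E1cB elimination gives the thermodynamically preferred tert-butyl (2S,4E)-4-[(4,5-dimethoxy-2-methylnaphthalen-1-yl)methylidene]-2-methyl-5-oxopyrrolidine-1-carboxylate F7.
- Lithium prop-2-en-1-olate in allyl alcohol–THF at 0 °C opens the Boc-activated lactam of F7 at its ring carbonyl and gives 15.

Step 10.
- What may go wrong: Acylation of the silyl diazoalkane by the hindered acid chloride may be sluggish. Dipolar cycloaddition at the enoyl double bond may compete, and adventitious acid may strip a Boc group.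
- Fallback: It avoids acylation of a diazoalkane altogether by using diazo transfer to a methyl ketone, sets out from 17 and rejoins at 20.
- Carbonyldiimidazole converts 17 into di-tert-butyl N-[(2S,4E)-5-(4,5-dimethoxy-2-methylnaphthalen-1-yl)-4-(imidazole-1-carbonyl)pent-4-en-2-yl]imidodicarbonate F8.
- C-Acylation of Mg(O2CCH2CO2CH2CH=CH2)2 by F8, with loss of CO2, gives prop-2-enyl (4E,6S)-6-[bis(tert-butoxycarbonyl)amino]-4-[(4,5-dimethoxy-2-methylnaphthalen-1-yl)methylidene]-3-oxoheptanoate F9.
- Decarboxylative deallylation with Pd(PPh3)4 and morpholine gives di-tert-butyl N-[(2S,4E)-4-acetyl-5-(4,5-dimethoxy-2-methylnaphthalen-1-yl)pent-4-en-2-yl]imidodicarbonate F10.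
- Kinetic deprotonation at the methyl group (LiHMDS, THF, −78 °C) and trapping with CF3CO2CH2CF3 give di-tert-butyl N-[(2S,4E)-5-(4,5-dimethoxy-2-methylnaphthalen-1-yl)-4-(4,4,4-trifluoro-3-oxobutanoyl)pent-4-en-2-yl]imidodicarbonate F11.
- Detrifluoroacetylative diazo transfer to F11 with 4-acetamidobenzenesulfonyl azide, Et3N and water in MeCN gives 20.

Further compounds
F1 | step 12 | (4,5-dimethoxy-2-methylnaphthalen-1-yl)boronic acid | OB(O)c1c(C)cc(OC)c2c(OC)cccc12
F2 | step 12 | tert-butyl N-[(2S)-1-(3,5-dimethoxyphenyl)propan-2-yl]carbamate | COc1cc(OC)cc(C[C@H](C)NC(=O)OC(C)(C)C)c1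
F3 | step 12 | tert-butyl N-[(2S)-1-(2-iodo-3,5-dimethoxyphenyl)propan-2-yl]carbamate | COc1cc(OC)c(I)c(C[C@H](C)NC(=O)OC(C)(C)C)c1
F4 | step 12 | tert-butyl N-[(2S)-1-[3,5-dimethoxy-2-(4,5-dimethoxy-2-methylnaphthalen-1-yl)phenyl]propan-2-yl]carbamate | COc1cc(OC)c(-c2c(C)cc(OC)c3c(OC)cccc23)c(C[C@H](C)NC(=O)OC(C)(C)C)c1
F5 | step 7 | tert-butyl (2S)-4-[(4,5-dimethoxy-2-methylnaphthalen-1-yl)(hydroxy)methyl]-2-methyl-5-oxopyrrolidine-1-carboxylate | C[C@H]1CC(C(O)c2c(C)cc(OC)c3c(OC)cccc23)C(=O)N1C(=O)OC(C)(C)C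
F6 | step 7 | tert-butyl (2S)-4-[(4,5-dimethoxy-2-methylnaphthalen-1-yl)(methylsulfonyloxy)methyl]-2-methyl-5-oxopyrrolidine-1-carboxylate | C[C@H]1CC(C(OS(C)(=O)=O)c2c(C)cc(OC)c3c(OC)cccc23)C(=O)N1C(=O)OC(C)(C)C
F7 | step 7 | tert-butyl (2S,4E)-4-[(4,5-dimethoxy-2-methylnaphthalen-1-yl)methylidene]-2-methyl-5-oxopyrrolidine-1-carboxylate | C[C@H]1C/C(=C\c2c(C)cc(OC)c3c(OC)cccc23)C(=O)N1C(=O)OC(C)(C)C
F8 | step 10 | di-tert-butyl N-[(2S,4E)-5-(4,5-dimethoxy-2-methylnaphthalen-1-yl)-4-(imidazole-1-carbonyl)pent-4-en-2-yl]imidodicarbonate | O=C(n1ccnc1)/C(C[C@H](C)N(C(=O)OC(C)(C)C)C(=O)OC(C)(C)C)=C/c1c(C)cc(OC)c2c(OC)cccc12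
F9 | step 10 | prop-2-enyl (4E,6S)-6-[bis(tert-butoxycarbonyl)amino]-4-[(4,5-dimethoxy-2-methylnaphthalen-1-yl)methylidene]-3-oxoheptanoate | C=CCOC(=O)CC(=O)/C(C[C@H](C)N(C(=O)OC(C)(C)C)C(=O)OC(C)(C)C)=C/c1c(C)cc(OC)c2c(OC)cccc12
F10 | step 10 | di-tert-butyl N-[(2S,4E)-4-acetyl-5-(4,5-dimethoxy-2-methylnaphthalen-1-yl)pent-4-en-2-yl]imidodicarbonate | CC(=O)/C(C[C@H](C)N(C(=O)OC(C)(C)C)C(=O)OC(C)(C)C)=C/c1c(C)cc(OC)c2c(OC)cccc12
F11 | step 10 | di-tert-butyl N-[(2S,4E)-5-(4,5-dimethoxy-2-methylnaphthalen-1-yl)-4-(4,4,4-trifluoro-3-oxobutanoyl)pent-4-en-2-yl]imidodicarbonate | O=C(CC(=O)C(F)(F)F)/C(C[C@H](C)N(C(=O)OC(C)(C)C)C(=O)OC(C)(C)C)=C/c1c(C)cc(OC)c2c(OC)cccc12
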